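## Structural features

The target is a cyclohex-1-ene. Its ring atoms are numbered here C1 (alkene carbon bearing the side chain), C2 (=CH), C3, C4, C5 and C6. C1 carries an (E)-acrylate, C10H=C11H–C12(=O)O, whose carboxyl is esterified with the secondary hydroxyl of (R)-3-(3,4-dihydroxyphenyl)lactic acid. C3, C6 and C5 each carry a free carboxyl (carbons C7, C8 and C9 respectively), and C4 carries a 3,4-dihydroxyphenyl ring.

C3 to C6 are four contiguous stereocentres, 3R,4S,5R,6R in this numbering. The three carboxyls lie on one face and the aryl group on the other: C3/C4 trans, C4/C5 trans, C5/C6 cis, and C7/C8 1,4-cis. The lactate centre is R.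

The fragile parts are the two catechols (air, oxidants, base), the dienoate ester of an α-hydroxy acid, and C3–H and C6–H, which are both allylic and α to a carboxyl. Of four carboxyls exactly one (C12) is esterified, so they must be told apart.

The real difficulty is the block C3–C6 in absolute sense, together with the position of the aryl group and the carboxyl differentiation.

The feature exploited is that C7–C3–C2=C1–C6–C8 is a ring-opened ortho-quinone: C7 and C8 are the two former carbonyl carbons, held 1,4-cis. In addition C9 on C5 is cis to C8, so it can be tied to C8 through a single oxygen atom.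

## Logic of the disconnections

**16 to 15.** The five O–allyl bonds (four catechol oxygens, the lactate carboxyl) are cut last. All five fall in one neutral palladium-catalysed step, which the dienoate, the free acids and the epimerisable C3 and C6 tolerate. The forward step must release two catechols without oxidant or strong base.

**15 to 13 by way of 14.** The bonds concerned are C7–C8, which is absent from the target, and the acyl bond C9–O(C8). Read backwards, the C3 and C6 carboxyls are joined into a two-carbon keto/ketal bridge and the C5 carboxyl becomes a lactone onto C8. This turns the cyclohexene into a rigid bicyclo[2.2.2]octenone in which the 1,4-cis and 5,6-cis relations cannot be otherwise, and in which C3 and C6 are non-enolisable bridgeheads. The demand on the forward step is to open the acyloxy ketal and cleave the resulting 1,2-diketone without touching the C12 ester.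

**13 to 9 and 12.** The C10=C11 bond is cut (olefination). The C12 carboxyl, with its lactate already attached, enters separately from the three ring carboxyls, so the differentiation problem never arises. The demand is E selectivity and a base mild enough for the lactate centre and the acyloxy ketal.

**9 to 8 to 7 and 6 (key).** C3–C4 and C5–C6 are cut as an intramolecular [4+2] retro-addition, then C8–O(acyl) as a retro-acyloxylation of a phenol. This leads back to an aromatic aldehyde and a cinnamic acid, both flat and achiral. The only stereocentre that has to be made is the ketal carbon C8, which is not in the target. It must be set by the oxidant, and the tether must relay it to C3, C4, C5 and C6.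

**6 to 5 and 3; 5 to 4; 3 to 1 (via 2).** The I–O bonds are cut: the carboxylate to be transferred is placed on a chiral aryl-λ3-iodane by ligand exchange, so that no other nucleophile competes in the key step. 3 comes from 1 by cutting three O–allyl bonds and re-forming the acid.

**12 to 11 to 10.** The ester C–O bond to the phosphonoacetyl group is cut, then three O–allyl bonds, back to the chiral-pool hydroxy acid. The demand is O-alkylation of phenols and carboxyl in the presence of the free secondary hydroxyl.

## Other disconnections considered

**Alternative 1:** This is the disconnection that comes to mind first. Cut C3–C4 and C5–C6 as an intermolecular Diels–Alder reaction of the acyclic cross-conjugated triene triester A1 with cinnamate 2, giving cyclohexene tetraester A2.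
- The two vinylogous arms of A1 are identical, so nothing decides which arm becomes ring carbon C3 and which remains the side chain. The four esters of A2 then have to be told apart to place the lactate on C12 alone.
- Both partners are electron-poor and the dienophile is β-aryl-substituted, so forcing conditions are expected, and the new semicyclic diene of A2 can add a second dienophile.
- The C3/C6 cis relation depends on diene geometry, the carboxyl-endo/aryl-exo orientation is not secured, and a monodentate ester dienophile offers no handle for absolute control.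
- In the chosen plan the diene is cyclic and locked s-cis, the tether fixes regio-, endo/exo and facial selectivity, and C12 arrives separately.

**Alternative 2:** Cut C3–C4, C5–C6 and C1=C2 as an amine-catalysed Michael/Michael/aldol-condensation cascade of a formylacetate ester, an arylidene malonate and a 4-oxobut-2-enoate. This gives cyclohexene carbaldehyde A3, followed by mono-decarboxylation at C5.
- C5 can only act as the central Michael donor if it is doubly activated. Its configuration would therefore be set afterwards by a decarboxylative protonation between two stereocentres, with no control element.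
- The formylacetate partner is an enolised 1,3-dicarbonyl and a poor enamine donor.
- C3 in A3 lies between an ester and a vinylogous formyl group and is labile under the amine catalyst.
- The step count is similar, but three selectivity problems remain open where the chosen plan has one.

**Alternative 3:** Cut C1=C2 and build the diene by ring-closing enyne metathesis (second-generation Grubbs catalyst) of the acyclic 1,7-enyne A4 to vinylcyclohexene A5, then cross-metathesis with an acrylate.
- The ring closure contributes no stereocontrol: all four stereocentres must be made on an open chain beforehand.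
- C3 and C6 of A4 are α to esters and respectively allylic and propargylic, hence prone to epimerisation and alkyne–allene isomerisation.
- Cross-metathesis on the 1,3-diene of A5 is not site-selective.
- The route is longer and places the difficulty in the acyclic precursor.

Key step: step 4

Assumptions: 10 and 4 are taken as purchasable in enantiopure form. The (R,R)-reagent 6 is assumed to deliver the carboxylate to the face of 7 that gives (R)-8; if the sense proves opposite, the mirror-image iodoarene from the other lactate would be used with no other change.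

## Steps

**Step 1**
Reactants: 1 caffeic acid, (E)-3-(3,4-dihydroxyphenyl)prop-2-enoic acid
Product: 3 (E)-3-[3,4-bis(allyloxy)phenyl]prop-2-enoic acid, via allyl ester 2 (not isolated)
Conditions: allyl bromide (3.5 equiv), K2CO3, DMF, 50 °C; then 2 M aq NaOH, MeOH, 50 °C; then aq HCl
Reagents that add atoms: allyl bromide C=CCBr
Why: Williamson O-allylation of the two phenoxides and the carboxylate, then saponification, which cleaves only the allyl ester because aryl allyl ethers are inert to hydroxide; the E alkene is untouched and no stereocentre is involved.

**Step 2**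
Reactants: 4 (R,R)-2-iodo-1,3-bis[1-(mesitylcarbamoyl)ethoxy]benzene
Product: 5 (R,R)-2-(diacetoxy-λ3-iodanyl)-1,3-bis[1-(mesitylcarbamoyl)ethoxy]benzene
Conditions: AcOOH (32% in AcOH, 1.5 equiv), AcOH, 30 °C
Reagents that add atoms: peracetic acid CC(=O)OO; acetic acid CC(=O)O
Why: Oxidation of an aryl iodide to its diacetoxy-λ3-iodane by peracetic acid is the standard preparation of such reagents; the electron-rich iodine is oxidised before the anilide groups, and the two lactamide stereocentres are not involved.

**Step 3**
Reactants: 5 diacetoxy-λ3-iodane; 3 (E)-3-[3,4-bis(allyloxy)phenyl]prop-2-enoic acid (2.05 equiv)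
Product: 6 (R,R)-2-(bis{(E)-3-[3,4-bis(allyloxy)phenyl]acryloyloxy}-λ3-iodanyl)-1,3-bis[1-(mesitylcarbamoyl)ethoxy]benzene
Conditions: PhCl, 40 °C, 20 mbar (AcOH distilled off)
Reagents that add atoms: none
Why: Carboxylate ligands on trivalent iodine exchange with free acids, and removal of the more volatile acetic acid drives the equilibrium to the bis(acyloxy)iodane (ligand exchange, as for PhI(O2CR)2 reagents); mild temperature and absence of strong acid keep the electron-rich alkene of 3 from being oxidised.

**Step 4**
Reactants: 7 vanillin, 4-hydroxy-3-methoxybenzaldehyde; 6 chiral bis(acyloxy)-λ3-iodane (1.1 equiv)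
Product: 9 tricyclic keto lactone aldehyde (lactone-bridged bicyclo[2.2.2]oct-5-en-2-one; see compound list), via acyloxy dienone 8 (not isolated)
Conditions: CH2Cl2, −40 → 0 °C; then PhMe (0.01 M), 60 °C
Reagents that add atoms: none
Why: Proposed new method: enantioselective intermolecular transfer of a carboxylate ligand from a chiral λ3-iodane to the methoxy-bearing ortho carbon of a phenol has not been shown; the reasoning is that 7 replaces one carboxylate on iodine by its phenoxide oxygen and the second carboxylate is then passed to C8 inside the pocket formed by the two hydrogen-bonded lactamide arms as 4 departs, and the closest known reaction types are the racemic Wessely acyloxylation/intramolecular Diels–Alder tandem with unsaturated acids and the enantioselective oxidative spirolactonisation of phenols bearing a tethered carboxylic acid with this class of chiral aryl-λ3-iodanes. Attack should go to C8 and not to the free ortho or the para carbon, because the methoxy group best stabilises the developing cation and the para carbon carries the formyl group, and no second nucleophile is present. Dienone 8 is a type 1 intramolecular Diels–Alder substrate with a three-atom tether (C8, O, C9): the suprafacial [4+2] addition across C3 and C6 closes the bicyclo[2.2.2]octenone, and the tether closes as the fused five-membered γ-lactone, the only regiochemistry such a short tether allows. That regiochemistry is also the polarity-matched one, since C6 is δ to the ketone and β to the formyl group and bonds to C5, the nucleophilic β-carbon of the dialkoxystyrene. C8 is set by the reagent; C3 and C6 follow because the tether reaches only the diene face that carries the acyloxy oxygen; C5 follows because C9 is part of the tether and must lie on the side of the C7–C8 bridge; C4 follows from the E geometry of the dienophile, which a concerted addition keeps and which places the aryl group over the C1=C2 bridge. The formyl group at C1 and high dilution should hold back the Diels–Alder dimerisation typical of such dienones.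

**Step 5**
Reactants: 10 (R)-danshensu, (2R)-3-(3,4-dihydroxyphenyl)-2-hydroxypropanoic acid
Product: 11 allyl (2R)-3-[3,4-bis(allyloxy)phenyl]-2-hydroxypropanoate
Conditions: allyl bromide (3.3 equiv), K2CO3, DMF, 25 °C
Reagents that add atoms: allyl bromide C=CCBr
Why: Williamson alkylation; K2CO3 deprotonates only the carboxylic acid and the two phenols, so the secondary hydroxyl stays free, and carbonate at room temperature does not enolise the α-hydroxy ester.

**Step 6**
Reactants: 11 allyl (2R)-3-[3,4-bis(allyloxy)phenyl]-2-hydroxypropanoate
Product: 12 allyl (2R)-3-[3,4-bis(allyloxy)phenyl]-2-{[2-(diethoxyphosphoryl)acetyl]oxy}propanoate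
Conditions: (EtO)2P(O)CH2CO2H, DCC, DMAP (cat.), CH2Cl2, 0 °C → rt
Reagents that add atoms: diethylphosphonoacetic acid CCOP(=O)(CC(=O)O)OCC
Why: Steglich esterification; the stereocentre belongs to the alcohol partner, which is acylated at oxygen with retention.

**Step 7**
Reactants: 9 tricyclic keto lactone aldehyde; 12 phosphonoacetate
Product: 13 keto lactone (E)-dienoate carrying the protected lactate on C12
Conditions: LiCl, i-Pr2NEt, MeCN, 0 °C → rt
Reagents that add atoms: none
Why: Horner–Wadsworth–Emmons olefination under Masamune–Roush conditions gives the E alkene C10=C11 from the stabilised phosphonate. The aldehyde is far more electrophilic than the bridged ketone C7, which cannot enolise (its α-carbons are a bridgehead and a quaternary centre), and the weak amine base spares the lactate centre and the acyloxy ketal.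

**Step 8**
Reactants: 13 keto lactone dienoate
Product: 15 penta-O-allyl tricarboxylic acid (target with five allyl groups), via diketo acid 14 (not isolated)
Conditions: LiOH (1.1 equiv), THF/H2O 3:1, 0 °C; then 30% H2O2 (3 equiv), LiOH (2.2 equiv), 0 °C; then aq HCl (pH 2)
Reagents that add atoms: lithium hydroxide [Li+].[OH-]; hydrogen peroxide OO
Why: The lactone is an acyloxy ketal, hence an activated ester that hydroxide should open at 0 °C in preference to the conjugated dienoate; the freed hemiketal expels methanol to give 1,2-diketone 14, which hydroperoxide cleaves at C7–C8 to two carboxylates (oxidative cleavage of an α-diketone by alkaline hydrogen peroxide). No stereocentre is touched: C3 and C6 are bridgeheads until the bond breaks and are α to carboxylates afterwards, so the 1,4-cis relation follows directly from the former bridge.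

**Step 9**
Reactants: 15 penta-O-allyl tricarboxylic acid
Product: 16 the target, (1R,2R,3S,4R)-6-[(E)-3-{[(1R)-1-carboxy-2-(3,4-dihydroxyphenyl)ethyl]oxy}-3-oxoprop-1-en-1-yl]-3-(3,4-dihydroxyphenyl)cyclohex-5-ene-1,2,4-tricarboxylic acid
Conditions: Pd(PPh3)4 (5 mol %), p-TolSO2Na (6 equiv), degassed THF/MeOH, rt; then aq HCl (pH 2), under argon
Reagents that add atoms: none
Why: Zerovalent palladium ionises the allyl ester and the four aryl allyl ethers to π-allyl complexes, which the soft sulfinate traps as allyl p-tolyl sulfone (Tsuji–Trost deallylation). The medium stays near neutral, so the dienoate, C3, C6 and the lactate ester are not endangered.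

## Compound list

1 | caffeic acid | OC(=O)/C=C/c1ccc(O)c(O)c1 | starting material
2 | allyl (E)-3-[3,4-bis(allyloxy)phenyl]prop-2-enoate | C=CCOC(=O)/C=C/c1ccc(OCC=C)c(OCC=C)c1 | intermediate
3 | (E)-3-[3,4-bis(allyloxy)phenyl]prop-2-enoic acid | OC(=O)/C=C/c1ccc(OCC=C)c(OCC=C)c1 | intermediate
4 | (R,R)-2-iodo-1,3-bis[1-(mesitylcarbamoyl)ethoxy]benzene | Cc1cc(C)c(NC(=O)[C@@H](C)Oc2cccc(O[C@H](C)C(=O)Nc3c(C)cc(C)cc3C)c2I)c(C)c1 | starting material
5 | diacetoxy-λ3-iodane of 4 | Cc1cc(C)c(NC(=O)[C@@H](C)Oc2cccc(O[C@H](C)C(=O)Nc3c(C)cc(C)cc3C)c2I(OC(C)=O)OC(C)=O)c(C)c1 | intermediate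
6 | bis{(E)-3-[3,4-bis(allyloxy)phenyl]acryloyloxy}-λ3-iodane of 4 | Cc1cc(C)c(NC(=O)[C@@H](C)Oc2cccc(O[C@H](C)C(=O)Nc3c(C)cc(C)cc3C)c2I(OC(=O)/C=C/c2ccc(OCC=C)c(OCC=C)c2)OC(=O)/C=C/c2ccc(OCC=C)c(OCC=C)c2)c(C)c1 | intermediate
7 | vanillin | COc1cc(C=O)ccc1O | starting material
8 | (6R)-6-{(E)-3-[3,4-bis(allyloxy)phenyl]acryloyloxy}-4-formyl-6-methoxycyclohexa-2,4-dien-1-one | O=CC1=C[C@@](OC)(OC(=O)/C=C/c2ccc(OCC=C)c(OCC=C)c2)C(=O)C=C1 | intermediate
9 | tricyclic keto lactone aldehyde: bicyclo[2.2.2]oct-5-en-2-one with bridgeheads C3 and C6, ketone C7, ketal carbon C8 (OMe and lactone O), γ-lactone C8–O–C9(=O)–C5, 3,4-bis(allyloxy)phenyl on C4 on the side of the C1=C2 bridge, CHO on C1 | O=CC1=C[C@@H]2[C@H](c4ccc(OCC=C)c(OCC=C)c4)[C@@H]3[C@H]1[C@@](OC)(OC3=O)C2=O | intermediate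
10 | (R)-danshensu, (2R)-3-(3,4-dihydroxyphenyl)-2-hydroxypropanoic acid | O[C@H](Cc1ccc(O)c(O)c1)C(=O)O | starting material
11 | allyl (2R)-3-[3,4-bis(allyloxy)phenyl]-2-hydroxypropanoate | O[C@H](Cc1ccc(OCC=C)c(OCC=C)c1)C(=O)OCC=C | intermediate
12 | allyl (2R)-3-[3,4-bis(allyloxy)phenyl]-2-{[2-(diethoxyphosphoryl)acetyl]oxy}propanoate | CCOP(=O)(OCC)CC(=O)O[C@H](Cc1ccc(OCC=C)c(OCC=C)c1)C(=O)OCC=C | intermediate
13 | keto lactone (E)-dienoate: 9 with CHO replaced by (E)-CH=CH–C(=O)O–[(R)-lactate of 11] | O=C(/C=C/C1=C[C@@H]2[C@H](c4ccc(OCC=C)c(OCC=C)c4)[C@@H]3[C@H]1[C@@](OC)(OC3=O)C2=O)O[C@H](Cc1ccc(OCC=C)c(OCC=C)c1)C(=O)OCC=C | intermediate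
14 | diketo acid: bicyclo[2.2.2]oct-5-ene-2,3-dione (C7, C8) with free C9 carboxyl on C5 | O=C(/C=C/C1=C[C@@H]2[C@H](c4ccc(OCC=C)c(OCC=C)c4)[C@@H](C(=O)O)[C@H]1C(=O)C2=O)O[C@H](Cc1ccc(OCC=C)c(OCC=C)c1)C(=O)OCC=C | intermediate
15 | penta-O-allyl tricarboxylic acid (target with four aryl allyl ethers and the lactate allyl ester) | O=C(/C=C/C1=C[C@@H](C(=O)O)[C@H](c2ccc(OCC=C)c(OCC=C)c2)[C@@H](C(=O)O)[C@H]1C(=O)O)O[C@H](Cc1ccc(OCC=C)c(OCC=C)c1)C(=O)OCC=C | intermediate
16 | CNP0327643.1 | O=C(/C=C/C1=C[C@@H](C(=O)O)[C@H](c2ccc(O)c(O)c2)[C@@H](C(=O)O)[C@H]1C(=O)O)O[C@H](Cc1ccc(O)c(O)c1)C(=O)O | target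

## Step count and least certain steps

Total step count: 9. Longest linear sequence: 6 (steps 1, 3, 4, 7, 8, 9; the line 2, 3, 4, 7, 8, 9 is equally long).

**Step 4 (key step, labelled).**
- Most likely failure: poor facial discrimination in the carboxylate transfer, because the carboxylate is not tethered to the phenol and the pocket of the reagent may not hold it.
- Next: erosion of the C8 configuration by acyloxy migration, or dimerisation of the dienone, if the cycloaddition is slow (the ester tether must adopt its less favoured rotamer).
- Fallback with known chemistry, setting out from 3 and 7: PhI(OAc)2 and 3 (2 equiv) under the conditions of step 3 give the achiral bis{(E)-3-[3,4-bis(allyloxy)phenyl]acryloyloxy}(phenyl)-λ3-iodane F1. F1 oxidises 7 in CH2Cl2 and the Wessely/Diels–Alder tandem runs without facial bias, giving 8 with its enantiomer, the (6S)-dienone F2, and then 9 with its enantiomer, the mirror-image keto lactone aldehyde F3. The racemate is taken through step 7 with enantiopure 12, giving 13 and the diastereomeric dienoate F4 (mirror-image cage, same (R)-lactate), which are separated by preparative HPLC. The fallback returns to the route at 13.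

**Step 3.**
- Most likely failure: incomplete ligand exchange, which leaves acetate on iodine; acetate would then be transferred in step 4 and give a dienone without dienophile.
- Fallback from 5: hydrolysis with aqueous NaOH gives the iodosylarene F5, which is condensed with 3 (2 equiv) in CHCl3 over MgSO4 to give 6 with water as the only by-product, so no competing carboxylate can remain. It returns at 6.

**Step 8.**
- Most likely failures: loss of the C12 ester by hydroxide or hydroperoxide; or peroxide attack on ketone C7 before the lactone has opened (a Baeyer–Villiger-type path that would leave C8 as a methyl ester); or benzilic-acid ring contraction of the diketone.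
- Fallback from 13, with neither hydroxide nor peroxide: Me3SnOH (1.2 equiv) in 1,2-dichloroethane at 60 °C opens only the activated acyloxy ketal; 14 is isolated; H5IO6 in THF/H2O at room temperature then cleaves the diketone hydrate to 15. This fallback makes no new compound (F0) and returns at 15.

**Step 7.**
- Most likely failure: attack of the phosphonate anion on the activated lactone carbonyl or on the strained ketone instead of the aldehyde, or partial epimerisation of the lactate centre by the base.
- Fallback from 11, with no base in the olefination: bromoacetyl bromide/pyridine gives the bromoacetate F6; PPh3 gives the phosphonium bromide F7; aqueous Na2CO3 gives the isolable stabilised ylide F8. F8 and 9 in PhMe at 50 °C give 13 by a Wittig reaction. It returns at 13.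

**Step 9.**
- Most likely failure: incomplete removal of all five allyl groups, C-allylation of the freed catechols by the π-allyl complex, or air oxidation of the catechols during isolation.
- Fallback from 15: [Ir(cod)(PMePh2)2]PF6 (activated with H2) in THF isomerises every allyl group to the (E)-prop-1-enyl group, giving the penta(prop-1-enyl) compound F9; dilute aqueous HCl in acetone then hydrolyses the enol ethers and the enol ester to 16.

## Further compounds

F1 | step 4 | bis{(E)-3-[3,4-bis(allyloxy)phenyl]acryloyloxy}(phenyl)-λ3-iodane | C=CCOc1ccc(/C=C/C(=O)OI(OC(=O)/C=C/c2ccc(OCC=C)c(OCC=C)c2)c2ccccc2)cc1OCC=C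
F2 | step 4 | (6S)-6-{(E)-3-[3,4-bis(allyloxy)phenyl]acryloyloxy}-4-formyl-6-methoxycyclohexa-2,4-dien-1-one (enantiomer of 8) | O=CC1=C[C@](OC)(OC(=O)/C=C/c2ccc(OCC=C)c(OCC=C)c2)C(=O)C=C1
F3 | step 4 | enantiomer of keto lactone aldehyde 9 | O=CC1=C[C@H]2[C@@H](c4ccc(OCC=C)c(OCC=C)c4)[C@H]3[C@@H]1[C@](OC)(OC3=O)C2=O
F4 | step 4 | diastereomer of 13 (mirror-image cage, (R)-lactate) | O=C(/C=C/C1=C[C@H]2[C@@H](c4ccc(OCC=C)c(OCC=C)c4)[C@H]3[C@@H]1[C@](OC)(OC3=O)C2=O)O[C@H](Cc1ccc(OCC=C)c(OCC=C)c1)C(=O)OCC=C
F5 | step 3 | (R,R)-2-iodosyl-1,3-bis[1-(mesitylcarbamoyl)ethoxy]benzene | Cc1cc(C)c(NC(=O)[C@@H](C)Oc2cccc(O[C@H](C)C(=O)Nc3c(C)cc(C)cc3C)c2I=O)c(C)c1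
F0 | step 8 | none | none
F6 | step 7 | allyl (2R)-3-[3,4-bis(allyloxy)phenyl]-2-(2-bromoacetoxy)propanoate | BrCC(=O)O[C@H](Cc1ccc(OCC=C)c(OCC=C)c1)C(=O)OCC=C
F7 | step 7 | phosphonium bromide from F6 and PPh3 | [Br-].O=C(C[P+](c1ccccc1)(c1ccccc1)c1ccccc1)O[C@H](Cc1ccc(OCC=C)c(OCC=C)c1)C(=O)OCC=C
F8 | step 7 | stabilised ylide, allyl (2R)-3-[3,4-bis(allyloxy)phenyl]-2-{[2-(triphenyl-λ5-phosphanylidene)acetyl]oxy}propanoate | O=C(C=P(c1ccccc1)(c1ccccc1)c1ccccc1)O[C@H](Cc1ccc(OCC=C)c(OCC=C)c1)C(=O)OCC=C
F9 | step 9 | penta[(E)-prop-1-enyl] isomer of 15 | O=C(/C=C/C1=C[C@@H](C(=O)O)[C@H](c2ccc(O/C=C/C)c(O/C=C/C)c2)[C@@H](C(=O)O)[C@H]1C(=O)O)O[C@H](Cc1ccc(O/C=C/C)c(O/C=C/C)c1)C(=O)O/C=C/C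
A1 | alternative 1 | dimethyl (2E,5E)-4-(2-methoxy-2-oxoethylidene)hepta-2,5-dienedioate | COC(=O)/C=C/C(=CC(=O)OC)/C=C/C(=O)OC
A2 | alternative 1 | cyclohexene tetraester (methyl esters at C7, C8 and C12, allyl ester at C9, 3,4-bis(allyloxy)phenyl at C4, ring configuration as in 15) | COC(=O)/C=C/C1=C[C@@H](C(=O)OC)[C@H](c2ccc(OCC=C)c(OCC=C)c2)[C@@H](C(=O)OCC=C)[C@H]1C(=O)OC
A3 | alternative 2 | cyclohexene carbaldehyde with geminal diester at C5 (tert-butyl esters at C7 and C8, CHO on C1) | O=CC1=C[C@@H](C(=O)OC(C)(C)C)[C@H](c2ccc(OCC=C)c(OCC=C)c2)C(C(=O)OC)(C(=O)OC)[C@H]1C(=O)OC(C)(C)C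
A4 | alternative 3 | acyclic 1,7-enyne triester (3,4-dimethoxyphenyl at C4, vinyl on C3, ethynyl on C6) | C=C[C@@H](C(=O)OC)[C@H](c1ccc(OC)c(OC)c1)[C@@H](C(=O)OC)[C@H](C#C)C(=O)OC
A5 | alternative 3 | 1-vinylcyclohexene triester | C=CC1=C[C@@H](C(=O)OC)[C@H](c2ccc(OC)c(OC)c2)[C@@H](C(=O)OC)[C@H]1C(=O)OC
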